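**Strategy.** Ring A of the target (C1–C5 and C10, eudesmane numbering) is read as a dearomatised phenol: O-3 sits para to the quaternary C10 and C4 carries the second oxygen. The C9–C10 bond is therefore made by intramolecular para-C-alkylation of a 3-alkyl-2-methoxy-4-methylphenoxide. In one operation this closes ring B, creates the C10 stereocentre and turns the flat arene into a 4-methoxy-1,4-dien-3-one that maps onto the C3/C4 diol. The precursor is a phenol bearing a 1-silyloxy-2-ethynyl-4-halobutyl chain from an auxiliary aldol: the benzylic silyloxy group steers the face of attack and later leaves to unveil C5=C6, and the ethynyl group is the latent acrylate.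

Key step: step 8

Remark: atoms are numbered as in eudesmane (ring A = C1–C5, C10; ring B = C5–C10; C14 on C10, C15 on C4, C11–C13 on C7); compounds 1, 7, 8 and 23 are assumed to be purchasable.

Step 1
Reactants: 1 2-methoxy-6-methylbenzaldehyde
Product: 5 3-hydroxy-2-methoxy-6-methylbenzaldehyde, via lithium α-amino alkoxide 2 (not isolated), via ring-lithiated alkoxide 3 (not isolated), via arylboronate 4 (not isolated)
Conditions: N-methylpiperazine, n-BuLi, THF, −20 °C, then 1; n-BuLi, TMEDA, −20 → 0 °C; B(OMe)3, −78 °C → rt; H2O2, aq. NaOH, 0 °C; aq. HCl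
Reagents that add atoms: hydrogen peroxide OO
Why: In situ protection of the aldehyde as its lithium α-amino alkoxide (a weak director) should let the methoxy group control a directed ortho-metalation at the ring carbon next to OMe, and borylation/peroxide oxidation followed by acid release of the aldehyde should give the phenol.

Step 2
Reactants: 5 3-hydroxy-2-methoxy-6-methylbenzaldehyde
Product: 6 3-[(tert-butyldimethylsilyl)oxy]-2-methoxy-6-methylbenzaldehyde
Conditions: TBSCl, imidazole, DMF, rt
Reagents that add atoms: tert-butyldimethylsilyl chloride CC(C)(C)[Si](C)(C)Cl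
Why: Standard phenol silylation, needed so that the acidic OH does not quench the titanium enolate of step 4.

Step 3
Reactants: 7 (R)-4-benzyl-1,3-thiazolidine-2-thione, 8 4-chlorobutanoyl chloride
Product: 9 (R)-4-benzyl-3-(4-chlorobutanoyl)-1,3-thiazolidine-2-thione
Conditions: Et3N, DMAP (cat.), CH2Cl2, 0 °C
Reagents that add atoms: none
Why: N-Acylation of the thiazolidinethione attaches the chiral auxiliary to the four-carbon unit that becomes C11, C7, C8 and C9.

Step 4
Reactants: 9 (R)-4-benzyl-3-(4-chlorobutanoyl)-1,3-thiazolidine-2-thione, 6 3-[(tert-butyldimethylsilyl)oxy]-2-methoxy-6-methylbenzaldehyde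
Product: 11 (R)-4-benzyl-3-[(2R,3R)-3-{3-[(tert-butyldimethylsilyl)oxy]-2-methoxy-6-methylphenyl}-2-(2-chloroethyl)-3-hydroxypropanoyl]-1,3-thiazolidine-2-thione, via chlorotitanium Z-enolate 10 (not isolated)
Conditions: TiCl4, i-Pr2NEt, NMP, CH2Cl2, 0 °C; then 6, 0 °C
Reagents that add atoms: none
Why: Titanium-mediated acyl-thiazolidinethione aldol addition in its Evans-syn mode: the Z-enolate should add through a chair transition state on the face away from the auxiliary benzyl group, setting C7 (2R) and C6 (3R) together as the syn aldol.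

Step 5
Reactants: 11 syn aldol adduct
Product: 12 (R)-4-benzyl-3-[(2R,3R)-3-[(tert-butyldimethylsilyl)oxy]-3-{3-[(tert-butyldimethylsilyl)oxy]-2-methoxy-6-methylphenyl}-2-(2-chloroethyl)propanoyl]-1,3-thiazolidine-2-thione
Conditions: TBSOTf, 2,6-lutidine, CH2Cl2, 0 °C
Reagents that add atoms: tert-butyldimethylsilyl triflate CC(C)(C)[Si](C)(C)OS(=O)(=O)C(F)(F)F
Why: Silyl triflate silylation of the hindered benzylic alcohol blocks retro-aldol and O-alkylation and makes O-6 the later leaving group.

Step 6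
Reactants: 12 bis-silyl ether
Product: 13 (2R,3R)-3-[(tert-butyldimethylsilyl)oxy]-3-{3-[(tert-butyldimethylsilyl)oxy]-2-methoxy-6-methylphenyl}-2-(2-chloroethyl)propanal
Conditions: DIBAL-H, CH2Cl2, −78 °C; Rochelle salt
Reagents that add atoms: none
Why: N-Acylthiazolidinethiones are reduced directly to aldehydes by DIBAL-H because the thione is a good leaving group; the C–Cl bond and both silyl ethers should survive at −78 °C.

Step 7
Reactants: 13 α-branched aldehyde
Product: 15 3-[(1R,2S)-1-[(tert-butyldimethylsilyl)oxy]-2-(2-chloroethyl)but-3-yn-1-yl]-2-methoxy-4-methylphenol, via aryl silyl ether alkyne 14 (not isolated)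
Conditions: dimethyl (1-diazo-2-oxopropyl)phosphonate, K2CO3, MeOH, 0 °C → rt
Reagents that add atoms: dimethyl (1-diazo-2-oxopropyl)phosphonate COP(=O)(OC)C(=[N+]=[N-])C(C)=O
Why: Ohira–Bestmann homologation should turn the aldehyde into the terminal alkyne (C11≡C13) with the C7 geometry unchanged (the descriptor changes only by CIP priority), and K2CO3/MeOH also cleaves the aryl but not the alkyl silyl ether.

Step 8
Reactants: 15 phenol alkyne chloride
Product: 17 (4aS,7S,8R)-8-[(tert-butyldimethylsilyl)oxy]-7-ethynyl-1-methoxy-4a-methyl-5,6,7,8-tetrahydronaphthalen-2(4aH)-one, via primary iodide 16 (not isolated)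
Conditions: NaI, Cs2CO3, MeCN (0.005 M), 70 °C
Reagents that add atoms: none
Why: After Finkelstein exchange the caesium phenoxide is an ambident nucleophile whose oxygen cannot reach C9 (a meta-bridged eight-membered ether would result), so SN2 displacement should occur through the carbon para to O⁻ (C10) in a 6-exo-tet closure of ring B that dearomatises ring A to the cross-conjugated dienone. The closest known reaction type is the intramolecular para-alkylative dearomatisation of phenols (phenoxide participation in halide or sulfonate displacement). C10 becomes quaternary and is controlled by C6: allylic 1,3-strain with the C4 methoxy group holds H-6 in the arene plane and the silyloxy group perpendicular to it, so the chain reaches C10 from the face anti to OTBS. In the chair-like transition state the syn-configured ethynyl group at C7 is equatorial, which places the C10 methyl cis to the C7 substituent. The step needs C- over O-alkylation, para (C10) over ortho (C4) attack and substitution over E2; the tether geometry, the methoxy group blocking C4, and a weak carbonate base at high dilution should secure these.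

Step 9
Reactants: 17 4-methoxy-1,4-dien-3-one
Product: 18 (4aS,7S,8R)-8-[(tert-butyldimethylsilyl)oxy]-7-ethynyl-1-methoxy-4a-methyl-4,4a,5,6,7,8-hexahydronaphthalen-2(3H)-one
Conditions: L-Selectride, THF, −78 °C; aq. NH4Cl
Reagents that add atoms: none
Why: Conjugate hydride reduction should occur at the unsubstituted β-carbon C1 (the C5 terminus is fully substituted and its α-carbon carries the donor methoxy group), and the enolate formed resists further reduction until work-up.

Step 10
Reactants: 18 α-methoxy enone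
Product: 20 (2S,4aS,7R)-7-ethynyl-2-hydroxy-4a-methyl-3,4,4a,5,6,7-hexahydronaphthalen-1(2H)-one, via allylic alcohol 19 (not isolated)
Conditions: NaBH4, CeCl3·7H2O, MeOH, −78 °C; then 1 M HCl, THF, 0 °C → rt
Reagents that add atoms: water O
Why: Luche reduction should give the 3β (equatorial) alcohol by axial hydride attack as in 10β-methyl-Δ4-3-ketones, and aqueous acid then hydrolyses the vinylogous acetal C4(OMe)=C5–C6(OTBS), expelling methanol and silanol to leave the C4 ketone conjugated with the new C5=C6 bond.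

Step 11
Reactants: 20 3β-hydroxy-4-oxo-5-ene
Product: 21 (1R,2S,4aS,7R)-7-ethynyl-1,4a-dimethyl-1,2,3,4,4a,5,6,7-octahydronaphthalene-1,2-diol
Conditions: MeMgBr (excess), CeCl3, THF, −78 °C
Reagents that add atoms: methylmagnesium bromide C[Mg]Br
Why: 1,2-Addition of the methyl-cerium/magnesium reagent to the C4 ketone, chelated to the C3 alkoxide, should occur from the α face anti to the axial C10 methyl (equatorial attack), giving the 4β-hydroxy-4α-methyl centre cis to O-3; excess reagent covers the OH and alkyne protons.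

Step 12
Reactants: 21 diol alkyne
Product: 22 methyl 2-[(2R,4aS,7S,8R)-7,8-dihydroxy-4a,8-dimethyl-2,3,4,4a,5,6,7,8-octahydronaphthalen-2-yl]prop-2-enoate
Conditions: Pd(OAc)2 (5 mol %), 2-(diphenylphosphino)pyridine, p-TsOH (cat.), CO (5 bar), MeOH/CH2Cl2, 45 °C
Reagents that add atoms: carbon monoxide [C-]#[O+]; methanol CO
Why: Pd–H/2-pyridylphosphine-catalysed Markovnikov methoxycarbonylation of a terminal alkyne places the ester on the internal carbon C11 and should give the 2-substituted acrylate, while the internal alkene does not react.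

Step 13
Reactants: 22 acrylate diol, 23 angelic acid [(Z)-2-methylbut-2-enoic acid]
Product: 25 methyl 2-[(2R,4aS,7S,8R)-7-{[(Z)-2-methylbut-2-enoyl]oxy}-8-hydroxy-4a,8-dimethyl-2,3,4,4a,5,6,7,8-octahydronaphthalen-2-yl]prop-2-enoate (target), via mixed anhydride 24 (not isolated)
Conditions: 23, 2,4,6-trichlorobenzoyl chloride, Et3N, toluene, rt; then 22, 80 °C
Reagents that add atoms: none
Why: Yamaguchi esterification through the mixed anhydride should acylate only the secondary equatorial 3-OH (the tertiary 4-OH is inert), and omitting DMAP should preserve the Z geometry of the angelate.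

**Compound list**

1 | 2-methoxy-6-methylbenzaldehyde | O=Cc1c(C)cccc1OC | starting material
2 | lithium (2-methoxy-6-methylphenyl)(4-methylpiperazin-1-yl)methanolate | [Li]OC(N1CCN(C)CC1)c1c(C)cccc1OC | intermediate
3 | 3-lithio derivative of 2 (Li ortho to OMe) | [Li]OC(N1CCN(C)CC1)c1c(C)ccc([Li])c1OC | intermediate
4 | dimethyl arylboronate derived from 3 | [Li]OC(N1CCN(C)CC1)c1c(C)ccc(B(OC)OC)c1OC | intermediate
5 | 3-hydroxy-2-methoxy-6-methylbenzaldehyde | O=Cc1c(C)ccc(O)c1OC | intermediate
6 | 3-[(tert-butyldimethylsilyl)oxy]-2-methoxy-6-methylbenzaldehyde | O=Cc1c(C)ccc(O[Si](C)(C)C(C)(C)C)c1OC | intermediate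
7 | (R)-4-benzyl-1,3-thiazolidine-2-thione | S=C1N[C@H](Cc2ccccc2)CS1 | starting material
8 | 4-chlorobutanoyl chloride | O=C(Cl)CCCCl | starting material
9 | (R)-4-benzyl-3-(4-chlorobutanoyl)-1,3-thiazolidine-2-thione | O=C(CCCCl)N1C(=S)SC[C@H]1Cc1ccccc1 | intermediate
10 | trichlorotitanium (Z)-enolate of 9 | Cl[Ti](Cl)(Cl)O/C(=C\CCCl)N1C(=S)SC[C@H]1Cc1ccccc1 | intermediate
11 | (2R,3R)-syn aldol adduct (3-hydroxy-3-aryl-2-(2-chloroethyl)propanoyl thiazolidinethione) | O=C([C@H](CCCl)[C@@H](O)c1c(C)ccc(O[Si](C)(C)C(C)(C)C)c1OC)N1C(=S)SC[C@H]1Cc1ccccc1 | intermediate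
12 | 3-O-TBS ether of 11 | O=C([C@H](CCCl)[C@@H](O[Si](C)(C)C(C)(C)C)c1c(C)ccc(O[Si](C)(C)C(C)(C)C)c1OC)N1C(=S)SC[C@H]1Cc1ccccc1 | intermediate
13 | (2R,3R)-3-[(TBS)oxy]-3-{3-[(TBS)oxy]-2-methoxy-6-methylphenyl}-2-(2-chloroethyl)propanal | O=C[C@H](CCCl)[C@@H](O[Si](C)(C)C(C)(C)C)c1c(C)ccc(O[Si](C)(C)C(C)(C)C)c1OC | intermediate
14 | (1R,2S)-1-{3-[(TBS)oxy]-2-methoxy-6-methylphenyl}-1-[(TBS)oxy]-2-(2-chloroethyl)but-3-yne | C#C[C@H](CCCl)[C@@H](O[Si](C)(C)C(C)(C)C)c1c(C)ccc(O[Si](C)(C)C(C)(C)C)c1OC | intermediate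
15 | 3-[(1R,2S)-1-[(TBS)oxy]-2-(2-chloroethyl)but-3-yn-1-yl]-2-methoxy-4-methylphenol | C#C[C@H](CCCl)[C@@H](O[Si](C)(C)C(C)(C)C)c1c(C)ccc(O)c1OC | intermediate
16 | 3-[(1R,2S)-1-[(TBS)oxy]-2-(2-iodoethyl)but-3-yn-1-yl]-2-methoxy-4-methylphenol | C#C[C@H](CCI)[C@@H](O[Si](C)(C)C(C)(C)C)c1c(C)ccc(O)c1OC | intermediate
17 | (4aS,7S,8R)-8-[(TBS)oxy]-7-ethynyl-1-methoxy-4a-methyl-5,6,7,8-tetrahydronaphthalen-2(4aH)-one | C#C[C@@H]1CC[C@@]2(C)C=CC(=O)C(OC)=C2[C@@H]1O[Si](C)(C)C(C)(C)C | intermediate
18 | (4aS,7S,8R)-8-[(TBS)oxy]-7-ethynyl-1-methoxy-4a-methyl-4,4a,5,6,7,8-hexahydronaphthalen-2(3H)-one | C#C[C@@H]1CC[C@@]2(C)CCC(=O)C(OC)=C2[C@@H]1O[Si](C)(C)C(C)(C)C | intermediate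
19 | (2S,4aS,7S,8R)-8-[(TBS)oxy]-7-ethynyl-1-methoxy-4a-methyl-2,3,4,4a,5,6,7,8-octahydronaphthalen-2-ol | C#C[C@@H]1CC[C@@]2(C)CC[C@H](O)C(OC)=C2[C@@H]1O[Si](C)(C)C(C)(C)C | intermediate
20 | (2S,4aS,7R)-7-ethynyl-2-hydroxy-4a-methyl-3,4,4a,5,6,7-hexahydronaphthalen-1(2H)-one | C#C[C@H]1C=C2[C@](C)(CC[C@H](O)C2=O)CC1 | intermediate
21 | (1R,2S,4aS,7R)-7-ethynyl-1,4a-dimethyl-1,2,3,4,4a,5,6,7-octahydronaphthalene-1,2-diol | C#C[C@H]1C=C2[C@](C)(CC[C@H](O)[C@]2(C)O)CC1 | intermediate
22 | methyl 2-[(2R,4aS,7S,8R)-7,8-dihydroxy-4a,8-dimethyl-2,3,4,4a,5,6,7,8-octahydronaphthalen-2-yl]prop-2-enoate | C=C(C(=O)OC)[C@H]1C=C2[C@](C)(CC[C@H](O)[C@]2(C)O)CC1 | intermediate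
23 | angelic acid, (Z)-2-methylbut-2-enoic acid | C/C=C(/C)C(=O)O | starting material
24 | angelic 2,4,6-trichlorobenzoic mixed anhydride | C/C=C(/C)C(=O)OC(=O)c1c(Cl)cc(Cl)cc1Cl | intermediate
25 | methyl 3β-angeloyloxy-4β-hydroxyeudesma-5,11(13)-dien-12-oate (CNP0283268.1) | C=C(C(=O)OC)[C@H]1C=C2[C@](C)(CC[C@H](OC(=O)/C(C)=C\C)[C@]2(C)O)CC1 | target

**Step count.** Total: 13 steps. Longest linear sequence: 12 steps (1, 2, 4–13 from compound 1); step 3 is a one-step side branch.

**Steps most likely to fail**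

Step 8 (key step). The para C-alkylation is slow, so E2 loss of HI from the primary iodide, attack through the methoxy-bearing ortho carbon C4, intermolecular O-alkylation, or base-induced alkyne–allene isomerisation at C7 may compete. The fallback replaces the anionic closure by an electrophilic one that needs no base and is para-selective. It sets out from 15: the phenol would be re-silylated (TBSCl, imidazole) to give 14, and chloride exchanged for iodide (NaI, acetone) to give the bis-silyl ether iodide F1. F1 would be treated with AgOTf in CH2Cl2 at −20 °C so that the neutral aryl silyl ether attacks the silver-activated C9–I bond through C10 (aryl participation, ipso-Friedel–Crafts-type dearomatisation). Loss of the silyl group from the silyloxocarbenium ion on work-up returns to the route at 17.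

Step 12. The acid co-catalyst may ionise the tertiary allylic alcohol, and the α-branched alkyne may lose Markovnikov regiocontrol. The fallback sets out from 21 and avoids acid: Ru-catalysed Markovnikov hydrosilylation (Et3SiH, [Cp*Ru(MeCN)3]PF6, CH2Cl2, 0 °C) would give the α-vinylsilane F2, and iododesilylation (NIS, HFIP, 0 °C) the vinyl iodide F3. Pd-catalysed methoxycarbonylation under basic conditions (Pd(PPh3)4, CO, MeOH, Et3N, 50 °C) then comes back to the route at 22.

Step 10. The α-hydroxy enone may enolise towards C3 and tautomerise to the conjugated diosphenol, or loss of the silyloxy group may stall at the β-silyloxy ketone. The fallback changes the order of events so that no free acyloin is formed. It sets out from 19, isolated after the Luche stage by neutral work-up. Acylation with the mixed anhydride 24 would give the 3-O-angeloyl enol ether F4, and acid hydrolysis (TsOH, wet THF) the 3-angeloyloxy-4-oxo-5-ene F5. Ketone-selective methyl addition (MeMgBr/CeCl3, −78 °C) would give the tertiary alcohol F6, and the conditions of step 12 applied to F6 come back to the route at 25.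

**Further compounds**

F1 | step 8 | (1R,2S)-1-{3-[(TBS)oxy]-2-methoxy-6-methylphenyl}-1-[(TBS)oxy]-2-(2-iodoethyl)but-3-yne | C#C[C@H](CCI)[C@@H](O[Si](C)(C)C(C)(C)C)c1c(C)ccc(O[Si](C)(C)C(C)(C)C)c1OC
F2 | step 12 | (1R,2S,4aS,7R)-1,4a-dimethyl-7-[1-(triethylsilyl)ethenyl]-1,2,3,4,4a,5,6,7-octahydronaphthalene-1,2-diol | C=C([Si](CC)(CC)CC)[C@H]1C=C2[C@](C)(CC[C@H](O)[C@]2(C)O)CC1
F3 | step 12 | (1R,2S,4aS,7R)-7-(1-iodoethenyl)-1,4a-dimethyl-1,2,3,4,4a,5,6,7-octahydronaphthalene-1,2-diol | C=C(I)[C@H]1C=C2[C@](C)(CC[C@H](O)[C@]2(C)O)CC1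
F4 | step 10 | (2S,4aS,7S,8R)-8-[(TBS)oxy]-7-ethynyl-1-methoxy-4a-methyl-2,3,4,4a,5,6,7,8-octahydronaphthalen-2-yl (Z)-2-methylbut-2-enoate | C#C[C@@H]1CC[C@@]2(C)CC[C@H](OC(=O)/C(C)=C\C)C(OC)=C2[C@@H]1O[Si](C)(C)C(C)(C)C
F5 | step 10 | (2S,4aS,7R)-7-ethynyl-4a-methyl-1-oxo-1,2,3,4,4a,5,6,7-octahydronaphthalen-2-yl (Z)-2-methylbut-2-enoate | C#C[C@H]1C=C2[C@](C)(CC[C@H](OC(=O)/C(C)=C\C)C2=O)CC1
F6 | step 10 | (1R,2S,4aS,7R)-7-ethynyl-1-hydroxy-1,4a-dimethyl-1,2,3,4,4a,5,6,7-octahydronaphthalen-2-yl (Z)-2-methylbut-2-enoate | C#C[C@H]1C=C2[C@](C)(CC[C@H](OC(=O)/C(C)=C\C)[C@]2(C)O)CC1
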